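## Retrosynthetic overview

1. **Feature.** Ring D is a meta-phenylene. Its only substituents are the ether oxygen to ring C and the CH2 next to the carbinol carbon. Its six carbons therefore divide into the four ring carbons of a cyclobut-2-enone (joined through C3 to that CH2) and the two carbons of an ethynyl ether on the ring C oxygen.
2. **Key disconnection.** The open chain undergoes a thermal cyclobutenone/ynol ether benzannulation, run intramolecularly. The 18-membered ring closes first (ketene/alkyne [2+2]) and ring D second (six-electron electrocyclisation). Ring D gains one extra hydroxyl (1,3,5 pattern), which is deleted through its triflate.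
3. **Chain assembly** (rings A, B and C are bought). A–O–B comes from a Chan–Lam coupling at the outset, B–CH2CH2–C from hydroboration/B-alkyl Suzuki coupling, and the (S)-carbinol from phosphoric-acid-catalysed allenylboration of the ring A aldehyde.
4. **Order of the two reactive ends.** A ynol ether would not survive dichloroketene, and a cyclobutenone would not survive n-BuLi. Ring C therefore carries the inert (E)-1,2-dichlorovinyl ether while the four-membered ring is built. The ketone is parked as the cyclobutenol during the elimination to the ethynyl ether and is restored by oxidation directly before the key step.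
5. **End game.** Triflation, palladium/formate reduction, fluoride, hydrogenolysis.

Key step: step 16

Assumption: the carbinol carbon of the target is (S) as read from the SMILES, and TRIP-type phosphoric acids are taken to keep their usual sense of induction with aryl aldehydes ((R)-acid to (R)-carbinol), so the (S)-acid is used; the configuration of the homopropargylic alcohol would be checked by Mosher ester analysis.

## Route

Step 1
Reactants: 1 methyl gallate
Product: 2 methyl 7-hydroxy-2,2-diphenyl-1,3-benzodioxole-5-carboxylate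
Conditions: Ph2CCl2 (1.5 equiv), neat, 170 °C, 15 min, argon sweep
Reagents that add atoms: dichlorodiphenylmethane, ClC(Cl)(c1ccccc1)c1ccccc1
Why: Catechol ketalisation with a gem-dichloride can only bridge two adjacent hydroxyls, so one of the two equivalent meta hydroxyls stays free in a single step, and the ketal later falls to hydrogenolysis together with the benzyl ether.

Step 2
Reactants: 2 methyl 7-hydroxy-2,2-diphenyl-1,3-benzodioxole-5-carboxylate; 3 (4-bromophenyl)boronic acid
Product: 4 methyl 7-(4-bromophenoxy)-2,2-diphenyl-1,3-benzodioxole-5-carboxylate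
Conditions: Cu(OAc)2 (1.5 equiv), pyridine (5 equiv), 4 Å MS, CH2Cl2, air, rt
Reagents that add atoms: none
Why: Chan–Lam O-arylation runs at room temperature, spares the C–Br bond and the ester, and is placed before any alkyne exists so that copper-mediated oxidative alkyne homocoupling cannot interfere.

Step 3
Reactants: 5 2,3-dihydroxybenzaldehyde
Product: 6 3-(benzyloxy)-2-hydroxybenzaldehyde
Conditions: NaH (2.2 equiv), DMSO, rt; BnBr (1.0 equiv), rt; 1 M HCl quench
Reagents that add atoms: benzyl bromide, BrCc1ccccc1
Why: Williamson mono-alkylation of the catechol dianion should take place at the 3-phenoxide, which unlike the 2-phenoxide is not stabilised by the ortho formyl group and is the more nucleophilic oxygen.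

Step 4
Reactants: 6 3-(benzyloxy)-2-hydroxybenzaldehyde; 7 methyltriphenylphosphonium bromide
Product: 8 2-(benzyloxy)-6-vinylphenol
Conditions: 7 (2.5 equiv), KOtBu (2.4 equiv), THF, 0 °C to rt
Reagents that add atoms: none
Why: Wittig methylenation tolerates the salicylaldehyde-type phenoxide when extra ylide is supplied, so no protecting group is needed on the 2-hydroxyl.

Step 5
Reactants: 8 2-(benzyloxy)-6-vinylphenol; 4 methyl 7-(4-bromophenoxy)-2,2-diphenyl-1,3-benzodioxole-5-carboxylate
Product: 10 methyl 7-{4-[2-(3-benzyloxy-2-hydroxyphenyl)ethyl]phenoxy}-2,2-diphenyl-1,3-benzodioxole-5-carboxylate, via bis(boryl) adduct 9 (not isolated)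
Conditions: 9-BBN-H (2.3 equiv), THF, 0 °C to rt; then 3 M aq K3PO4, 4, PdCl2(dppf) (5 mol %), DMF, 50 °C
Reagents that add atoms: 9-borabicyclo[3.3.1]nonane, B1C2CCCC1CCC2 (its atoms stay only in 9 and are lost again in 10)
Why: Anti-Markovnikov hydroboration of the styrene followed by B-alkyl Suzuki–Miyaura coupling forms the ring B–CH2 bond and gives the saturated bridge without a hydrogenation that would endanger the benzyl ether, the phenol being only borylated in passing and released by the aqueous base.

Step 6
Reactants: 10 bibenzyl phenol ester; 11 trichloroethylene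
Product: 12 (E)-1,2-dichlorovinyl ether of 10 (ring C 2-oxygen now bears CCl=CHCl)
Conditions: 11 (3 equiv), K2CO3 (3 equiv), DMF, 70 °C
Reagents that add atoms: none
Why: Base-induced loss of HCl from trichloroethylene gives dichloroacetylene, to which the phenoxide adds in anti fashion, and the resulting dichlorovinyl ether is a masked ynol ether too electron-poor to react with ketenes.

Step 7
Reactants: 12 dichlorovinyl ether ester
Product: 13 ring A benzylic alcohol (CO2Me of 12 replaced by CH2OH)
Conditions: DIBAL-H (2.5 equiv), CH2Cl2, −78 to 0 °C; aq Rochelle salt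
Reagents that add atoms: none
Why: Hydride reduction of the aryl ester with DIBAL-H at low temperature leaves vinylic C–Cl bonds, ketal and benzyl ether untouched.

Step 8
Reactants: 13 ring A benzylic alcohol
Product: 14 ring A aldehyde (CH2OH of 13 replaced by CHO)
Conditions: MnO2 (15 equiv), CH2Cl2, rt
Reagents that add atoms: none
Why: Activated MnO2 oxidises the electron-rich benzylic alcohol selectively and stops at the aldehyde.

Step 9
Reactants: 14 ring A aldehyde; 15 allenylboronic acid pinacol ester
Product: 17 (S)-homopropargylic alcohol (ring A–CH(OH)–CH2–C≡CH), via O-boryl ether 16 (not isolated)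
Conditions: 15 (1.5 equiv), (S)-TRIP (10 mol %), 4 Å MS, toluene, −20 °C; aq NaHCO3 work-up
Reagents that add atoms: none
Why: Chiral-phosphoric-acid-catalysed allenylboration passes through a closed six-membered SE2' transition state that gives only the propargyl (not allenyl) carbinol, and the (S)-acid, bound to a boronate oxygen and the formyl hydrogen, should expose the Si face of the aldehyde and so set the (S) centre.

Step 10
Reactants: 17 (S)-homopropargylic alcohol
Product: 18 (S)-tert-butyldimethylsilyl ether of 17
Conditions: TBSCl (1.5 equiv), imidazole (3 equiv), DMF, rt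
Reagents that add atoms: tert-butyldimethylsilyl chloride, CC(C)(C)[Si](C)(C)Cl
Why: Standard silylation protects the only hydroxyl without touching the stereocentre, and the silyl ether stands ketene, zinc, n-BuLi and heat.

Step 11
Reactants: 18 silyl ether alkyne; 19 trichloroacetyl chloride
Product: 20 (S)-4,4-dichloro-3-substituted cyclobut-2-enone (chain CH2 on C3)
Conditions: 19 (3 equiv, slow addition), Zn–Cu couple (6 equiv), Et2O/DME, rt
Reagents that add atoms: none
Why: Dichloroketene–alkyne [2+2] cycloaddition joins the ketene carbonyl carbon to the terminal alkyne carbon so that the chain ends up on C3, DME ties up ZnCl2, and the dichlorovinyl ether and the arenes are too unreactive to compete.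

Step 12
Reactants: 20 dichlorocyclobutenone
Product: 21 (S)-3-substituted cyclobut-2-enone still bearing the dichlorovinyl ether on ring C
Conditions: Zn dust (5 equiv), TMEDA (5 equiv), AcOH (5 equiv), EtOH, 0 °C to rt
Reagents that add atoms: none
Why: Zinc reduction of the alpha,alpha-dichloroketone in TMEDA-buffered acetic acid is the established mild dechlorination that avoids over-reduction and double-bond migration and leaves vinylic chlorides alone.

Step 13
Reactants: 21 cyclobutenone
Product: 22 3-substituted cyclobut-2-en-1-ol (both epimers at the new carbinol; of no consequence)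
Conditions: NaBH4 (1.2 equiv), CeCl3·7H2O (1.2 equiv), MeOH/THF, −78 to −40 °C
Reagents that add atoms: none
Why: Luche 1,2-reduction parks the electrophilic and base-sensitive enone as an allylic alcohol, because the ketone would add n-BuLi or lose silanolate through its dienolate in the next step.

Step 14
Reactants: 22 cyclobutenol
Product: 25 ring C ethynyl ether cyclobutenol, via lithium alkoxide of the chloroethynyl ether 23 (not isolated), via dilithiated ethynyl ether 24 (not isolated)
Conditions: n-BuLi (3.5 equiv), THF, −78 °C, 1.5 h; sat. aq NH4Cl at −78 °C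
Reagents that add atoms: n-butyllithium, [Li]CCCC (lithium stays only in 23 and 24)
Why: This is the standard dichlorovinyl ether to ynol ether conversion (metalation, loss of LiCl, chlorine–lithium exchange), one further equivalent only deprotonates the hydroxyl, and the cold quench keeps the lithium cyclobutenoxide from electrocyclic opening.

Step 15
Reactants: 25 ethynyl ether cyclobutenol
Product: 26 benzannulation precursor: (S)-3-substituted cyclobut-2-enone on the carbinol CH2 plus ethynyl ether on ring C
Conditions: Dess–Martin periodinane (1.3 equiv), NaHCO3 (5 equiv), CH2Cl2, 0 °C; Florisil filtration, used at once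
Reagents that add atoms: none
Why: Buffered Dess–Martin oxidation of the allylic alcohol is neutral enough for the acid-sensitive ynol ether and the base-sensitive enone, so the two reactive termini coexist only from this point on.

Step 16
Reactants: 26 benzannulation precursor
Product: 31 protected macrocycle bearing one surplus hydroxyl on ring D (1-O-ring C; 3-OH; 5-CH2), via vinylketene 27 (not isolated), via vinylcyclobutenone 28 (not isolated), via dienylketene 29 (not isolated), via cyclohexadienone 30 (not isolated)
Conditions: degassed toluene, 110 °C, syringe-pump addition of 26 over 24 h to a final 0.5 mM, then 110 °C, 6 h, silylated glassware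
Reagents that add atoms: none
Why: Proposed new method: heat opens the cyclobutenone of 26 reversibly (conrotatory four-electron electrocyclic opening) to vinylketene 27, whose ketene unit adds [2+2] across the tethered ethynyl ether to give 28, which opens again to dienylketene 29, closes by a six-electron electrocyclisation to dienone 30 and tautomerises to phenol 31. The closest known reaction type is the intermolecular Danheiser benzannulation of 3-alkylcyclobutenones with alkoxy- and siloxyalkynes; the new element is that both partners sit at the ends of one chain, so that the cycloaddition is at the same time a macrocyclisation. The 18-membered ring is closed end to end in the [2+2] event by the bond between the ketene alpha-carbon and the aryloxy-bearing alkyne carbon, and ring D is closed afterwards by the disrotatory closure between the ketene carbon of 29 and its terminal =CH2, so that in the net result the two alkyne carbons are inserted between C1 and C2 of the cyclobutenone (two new C–C bonds). No stereocentre is created in 31 (the sp3 ring carbon of 28 is flattened again), and the neutral medium leaves the silylated (S)-carbinol untouched. The step needs head-to-tail regiochemistry, which the polarisation of the ynol ether secures (its nucleophilic terminal CH attacks the ketene carbonyl carbon, placing the ring C oxygen meta to the CH2 and to the new OH), and it needs ring closure to beat oligomerisation and acylation of 31, which slow addition secures together with the fact that untrapped 27 merely falls back to 26. An aryl ethynyl ether has no hydrogen placed for a retro-ene loss of ketene, so it should stand the long heating.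

Step 17
Reactants: 31 macrocyclic phenol
Product: 32 ring D aryl triflate
Conditions: Tf2O (1.3 equiv), pyridine (3 equiv), CH2Cl2, 0 °C
Reagents that add atoms: trifluoromethanesulfonic anhydride, O=S(=O)(OS(=O)(=O)C(F)(F)F)C(F)(F)F
Why: O-Sulfonylation of the only free hydroxyl activates the surplus C–O bond for reduction under conditions harmless to silyl ether, ketal and benzyl ether.

Step 18
Reactants: 32 ring D aryl triflate
Product: 33 protected macrocycle with ring D as the plain meta-phenylene
Conditions: Pd(OAc)2 (5 mol %), dppf (6 mol %), HCO2H (3 equiv), Et3N (4 equiv), DMF, 70 °C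
Reagents that add atoms: none
Why: Palladium-catalysed formate reduction of aryl triflates (oxidative addition, decarboxylation of formate to a palladium hydride, reductive elimination) replaces OTf by H, and the homogeneous catalyst does not cleave benzylic ethers.

Step 19
Reactants: 33 protected macrocycle
Product: 34 (S)-carbinol with ketal and benzyl ether still in place
Conditions: TBAF (1.5 equiv), THF, 0 °C to rt
Reagents that add atoms: none
Why: Fluoride desilylation is done while all phenols are still masked, so no para-hydroxybenzyl system exists that could ionise and erode the stereocentre.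

Step 20
Reactants: 34 (S)-carbinol
Product: 35 target CNP0333307.1 as the (S) enantiomer
Conditions: H2 (1 atm), 10 % Pd/C, EtOAc/EtOH, rt, stopped at full conversion
Reagents that add atoms: none
Why: Neutral hydrogenolysis cleaves the phenolic benzyl ether and the diphenylmethylene ketal, while secondary benzylic alcohols are normally retained in the absence of acid, as in the final debenzylation of para-hydroxyphenyl carbinols.

## Compound list

| No. | Name | SMILES | Role |
|---|---|---|---|
| 1 | methyl gallate | COC(=O)c1cc(O)c(O)c(O)c1 | starting material |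
| 2 | methyl 7-hydroxy-2,2-diphenyl-1,3-benzodioxole-5-carboxylate | COC(=O)c1cc2OC(c3ccccc3)(c3ccccc3)Oc2c(O)c1 | intermediate |
| 3 | (4-bromophenyl)boronic acid | OB(O)c1ccc(Br)cc1 | starting material |
| 4 | methyl 7-(4-bromophenoxy)-2,2-diphenyl-1,3-benzodioxole-5-carboxylate | COC(=O)c1cc2OC(c3ccccc3)(c3ccccc3)Oc2c(c1)Oc1ccc(Br)cc1 | intermediate |
| 5 | 2,3-dihydroxybenzaldehyde | O=Cc1cccc(O)c1O | starting material |
| 6 | 3-(benzyloxy)-2-hydroxybenzaldehyde | O=Cc1cccc(OCc2ccccc2)c1O | intermediate |
| 7 | methyltriphenylphosphonium bromide | C[P+](c1ccccc1)(c1ccccc1)c1ccccc1.[Br-] | starting material |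
| 8 | 2-(benzyloxy)-6-vinylphenol | C=Cc1cccc(OCc2ccccc2)c1O | intermediate |
| 9 | bis(boryl) adduct (9-BBN on the chain terminus and on the phenol oxygen) | B1(CCc2cccc(OCc3ccccc3)c2OB2C3CCCC2CCC3)C2CCCC1CCC2 | intermediate (not isolated) |
| 10 | bibenzyl phenol ester | COC(=O)c1cc2OC(c3ccccc3)(c3ccccc3)Oc2c(c1)Oc1ccc(cc1)CCc1cccc(OCc2ccccc2)c1O | intermediate |
| 11 | trichloroethylene | ClC=C(Cl)Cl | starting material |
| 12 | (E)-1,2-dichlorovinyl ether ester | COC(=O)c1cc2OC(c3ccccc3)(c3ccccc3)Oc2c(c1)Oc1ccc(cc1)CCc1cccc(OCc2ccccc2)c1O/C(Cl)=C\Cl | intermediate |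
| 13 | ring A benzylic alcohol | OCc1cc2OC(c3ccccc3)(c3ccccc3)Oc2c(c1)Oc1ccc(cc1)CCc1cccc(OCc2ccccc2)c1O/C(Cl)=C\Cl | intermediate |
| 14 | ring A aldehyde | O=Cc1cc2OC(c3ccccc3)(c3ccccc3)Oc2c(c1)Oc1ccc(cc1)CCc1cccc(OCc2ccccc2)c1O/C(Cl)=C\Cl | intermediate |
| 15 | allenylboronic acid pinacol ester | C=C=CB1OC(C)(C)C(C)(C)O1 | starting material |
| 16 | (S)-O-(pinacolboryl) homopropargylic ether | C#CC[C@H](OB1OC(C)(C)C(C)(C)O1)c1cc2OC(c3ccccc3)(c3ccccc3)Oc2c(c1)Oc1ccc(cc1)CCc1cccc(OCc2ccccc2)c1O/C(Cl)=C\Cl | intermediate (not isolated) |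
| 17 | (S)-homopropargylic alcohol | C#CC[C@H](O)c1cc2OC(c3ccccc3)(c3ccccc3)Oc2c(c1)Oc1ccc(cc1)CCc1cccc(OCc2ccccc2)c1O/C(Cl)=C\Cl | intermediate |
| 18 | (S)-TBS ether of 17 | C#CC[C@H](O[Si](C)(C)C(C)(C)C)c1cc2OC(c3ccccc3)(c3ccccc3)Oc2c(c1)Oc1ccc(cc1)CCc1cccc(OCc2ccccc2)c1O/C(Cl)=C\Cl | intermediate |
| 19 | trichloroacetyl chloride | ClC(=O)C(Cl)(Cl)Cl | starting material |
| 20 | (S)-4,4-dichlorocyclobutenone | O=C1C=C(C1(Cl)Cl)C[C@H](O[Si](C)(C)C(C)(C)C)c1cc2OC(c3ccccc3)(c3ccccc3)Oc2c(c1)Oc1ccc(cc1)CCc1cccc(OCc2ccccc2)c1O/C(Cl)=C\Cl | intermediate |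
| 21 | (S)-cyclobutenone with dichlorovinyl ether | O=C1C=C(C1)C[C@H](O[Si](C)(C)C(C)(C)C)c1cc2OC(c3ccccc3)(c3ccccc3)Oc2c(c1)Oc1ccc(cc1)CCc1cccc(OCc2ccccc2)c1O/C(Cl)=C\Cl | intermediate |
| 22 | cyclobutenol with dichlorovinyl ether (epimers at the ring carbinol) | OC1C=C(C1)C[C@H](O[Si](C)(C)C(C)(C)C)c1cc2OC(c3ccccc3)(c3ccccc3)Oc2c(c1)Oc1ccc(cc1)CCc1cccc(OCc2ccccc2)c1O/C(Cl)=C\Cl | intermediate |
| 23 | lithium alkoxide of the chloroethynyl ether | [Li]OC1C=C(C1)C[C@H](O[Si](C)(C)C(C)(C)C)c1cc2OC(c3ccccc3)(c3ccccc3)Oc2c(c1)Oc1ccc(cc1)CCc1cccc(OCc2ccccc2)c1OC#CCl | intermediate (not isolated) |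
| 24 | dilithiated ethynyl ether | [Li]OC1C=C(C1)C[C@H](O[Si](C)(C)C(C)(C)C)c1cc2OC(c3ccccc3)(c3ccccc3)Oc2c(c1)Oc1ccc(cc1)CCc1cccc(OCc2ccccc2)c1OC#C[Li] | intermediate (not isolated) |
| 25 | ethynyl ether cyclobutenol | OC1C=C(C1)C[C@H](O[Si](C)(C)C(C)(C)C)c1cc2OC(c3ccccc3)(c3ccccc3)Oc2c(c1)Oc1ccc(cc1)CCc1cccc(OCc2ccccc2)c1OC#C | intermediate |
| 26 | benzannulation precursor | O=C1C=C(C1)C[C@H](O[Si](C)(C)C(C)(C)C)c1cc2OC(c3ccccc3)(c3ccccc3)Oc2c(c1)Oc1ccc(cc1)CCc1cccc(OCc2ccccc2)c1OC#C | intermediate |
| 27 | vinylketene | O=C=CC(=C)C[C@H](O[Si](C)(C)C(C)(C)C)c1cc2OC(c3ccccc3)(c3ccccc3)Oc2c(c1)Oc1ccc(cc1)CCc1cccc(OCc2ccccc2)c1OC#C | intermediate (not isolated) |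
| 28 | macrocyclic 3-aryloxy-4-vinylcyclobutenone | O=C1C=C2C1C(=C)C[C@H](O[Si](C)(C)C(C)(C)C)c1cc3OC(c4ccccc4)(c4ccccc4)Oc3c(c1)Oc1ccc(cc1)CCc1cccc(OCc3ccccc3)c1O2 | intermediate (not isolated) |
| 29 | macrocyclic dienylketene | O=C=C/C2=C\C(=C)C[C@H](O[Si](C)(C)C(C)(C)C)c1cc3OC(c4ccccc4)(c4ccccc4)Oc3c(c1)Oc1ccc(cc1)CCc1cccc(OCc3ccccc3)c1O2 | intermediate (not isolated) |
| 30 | macrocyclic cyclohexa-2,4-dienone | O=C1C=C2C=C(C1)C[C@H](O[Si](C)(C)C(C)(C)C)c1cc3OC(c4ccccc4)(c4ccccc4)Oc3c(c1)Oc1ccc(cc1)CCc1cccc(OCc3ccccc3)c1O2 | intermediate (not isolated) |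
| 31 | protected macrocycle with surplus ring D hydroxyl | Oc1cc2cc(c1)C[C@H](O[Si](C)(C)C(C)(C)C)c1cc3OC(c4ccccc4)(c4ccccc4)Oc3c(c1)Oc1ccc(cc1)CCc1cccc(OCc3ccccc3)c1O2 | intermediate |
| 32 | ring D triflate | FC(F)(F)S(=O)(=O)Oc1cc2cc(c1)C[C@H](O[Si](C)(C)C(C)(C)C)c1cc3OC(c4ccccc4)(c4ccccc4)Oc3c(c1)Oc1ccc(cc1)CCc1cccc(OCc3ccccc3)c1O2 | intermediate |
| 33 | deoxygenated protected macrocycle | c1cc2cc(c1)C[C@H](O[Si](C)(C)C(C)(C)C)c1cc3OC(c4ccccc4)(c4ccccc4)Oc3c(c1)Oc1ccc(cc1)CCc1cccc(OCc3ccccc3)c1O2 | intermediate |
| 34 | (S)-carbinol, ketal and benzyl ether in place | c1cc2cc(c1)C[C@H](O)c1cc3OC(c4ccccc4)(c4ccccc4)Oc3c(c1)Oc1ccc(cc1)CCc1cccc(OCc3ccccc3)c1O2 | intermediate |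
| 35 | CNP0333307.1, (S) enantiomer | Oc1cc2cc(c1O)Oc1ccc(cc1)CCc1cccc(O)c1Oc1cccc(c1)C[C@@H]2O | target |

## Step count

- Total step count: 20.
- Longest linear sequence: 18 steps (1, 2, 5 to 20) from methyl gallate.

## Steps most likely to fail

**1. Step 16.**
Three things may go wrong. Capture of the vinylketene by the ynol ether, or by the already formed phenol, of a second molecule may outrun the end-to-end ring closure. The ethynyl ether may polymerise during the long heating. The cascade may stall before the second ring opening.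

The fallback uses known chemistry: the benzannulation in its established intermolecular form, then a B-alkyl Suzuki macrocyclisation. It sets out from 4 and 8 and comes back at 31.

On the ring A/B side, ester 4 is reduced with DIBAL-H to the benzylic alcohol F1 and oxidised with MnO2 to the aldehyde F2. Allenylboration with 15 under (S)-TRIP gives the (S)-homopropargylic alcohol F3, and TBSCl gives the silyl ether F4. Dichloroketene from 19 and Zn–Cu gives the dichlorocyclobutenone F5, and Zn/TMEDA/AcOH gives the bromoaryl cyclobutenone F6.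

On the ring C side, phenol 8 is converted with 11 and K2CO3 into the dichlorovinyl ether F7. Treatment with n-BuLi (2.2 equiv) in Et2O at −78 °C then gives the ethynyl ether F8. No ketone is present here, and carbolithiation of the styrene is slow in ether at this temperature.

Heating F6 with F8 in toluene at 80 to 110 °C should give the open-chain ring D phenol F9. Hydroboration of its vinyl group with 9-BBN-H gives the borane F10. Slow addition of F10 to PdCl2(dppf) and aqueous K3PO4 in DMF/THF closes the 18-membered ring at the ring B–CH2 bond to give 31.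

**2. Step 14.**
The lithium cyclobutenoxide may undergo alkoxide-accelerated electrocyclic ring opening if the mixture has to be warmed, and the chlorine–lithium exchange may remain incomplete at −78 °C.

The fallback masks the alkoxide instead of relying on temperature. It sets out from 22 and comes back at 25. TMSCl and imidazole give the trimethylsilyl ether F11. n-BuLi (2.5 equiv) in THF, now free to be warmed to −40 °C, gives the ethynyl ether silyl ether F12. K2CO3 in MeOH at 0 °C, harmless to the base-stable ynol ether and to the TBS ether, removes the trimethylsilyl group to give 25.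

**3. Step 20.**
Hydrogenolysis of the benzylic C–O bond of the free carbinol may compete while the slower ketal cleavage is driven to completion.

The fallback reverses the order of deprotection. It sets out from 33 and comes back at 35. Hydrogenolysis (H2, Pd/C, EtOAc/EtOH) is run on 33, whose bulky silyl ether shields the benzylic C–O bond, to give the triphenol silyl ether F13. Et3N·3HF in MeCN at rt then removes the silyl group under nearly neutral conditions to give 35.

## Further compounds

F1 | step 16 | benzylic alcohol from 4 | OCc1cc2OC(c3ccccc3)(c3ccccc3)Oc2c(c1)Oc1ccc(Br)cc1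
F2 | step 16 | 7-(4-bromophenoxy)-2,2-diphenyl-1,3-benzodioxole-5-carbaldehyde | O=Cc1cc2OC(c3ccccc3)(c3ccccc3)Oc2c(c1)Oc1ccc(Br)cc1
F3 | step 16 | (S)-homopropargylic alcohol of the ring A/B bromide | C#CC[C@H](O)c1cc2OC(c3ccccc3)(c3ccccc3)Oc2c(c1)Oc1ccc(Br)cc1
F4 | step 16 | (S)-TBS ether of F3 | C#CC[C@H](O[Si](C)(C)C(C)(C)C)c1cc2OC(c3ccccc3)(c3ccccc3)Oc2c(c1)Oc1ccc(Br)cc1
F5 | step 16 | (S)-4,4-dichlorocyclobutenone of the ring A/B bromide | O=C1C=C(C1(Cl)Cl)C[C@H](O[Si](C)(C)C(C)(C)C)c1cc2OC(c3ccccc3)(c3ccccc3)Oc2c(c1)Oc1ccc(Br)cc1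
F6 | step 16 | (S)-bromoaryl cyclobutenone | O=C1C=C(C1)C[C@H](O[Si](C)(C)C(C)(C)C)c1cc2OC(c3ccccc3)(c3ccccc3)Oc2c(c1)Oc1ccc(Br)cc1
F7 | step 16 | 1-(benzyloxy)-2-[(E)-1,2-dichlorovinyloxy]-3-vinylbenzene | C=Cc1cccc(OCc2ccccc2)c1O/C(Cl)=C\Cl
F8 | step 16 | 1-(benzyloxy)-2-(ethynyloxy)-3-vinylbenzene | C=Cc1cccc(OCc2ccccc2)c1OC#C
F9 | step 16 | open-chain ring D phenol with vinyl and bromide termini | Oc1cc(Oc2c(C=C)cccc2OCc2ccccc2)cc(c1)C[C@H](O[Si](C)(C)C(C)(C)C)c1cc2OC(c3ccccc3)(c3ccccc3)Oc2c(c1)Oc1ccc(Br)cc1
F10 | step 16 | B-alkyl borane of F9 (phenol oxygen also borylated) | B1(CCc2cccc(OCc3ccccc3)c2Oc2cc(OB3C4CCCC3CCC4)cc(c2)C[C@H](O[Si](C)(C)C(C)(C)C)c2cc3OC(c4ccccc4)(c4ccccc4)Oc3c(c2)Oc2ccc(Br)cc2)C2CCCC1CCC2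
F11 | step 14 | trimethylsilyl ether of 22 | C[Si](C)(C)OC1C=C(C1)C[C@H](O[Si](C)(C)C(C)(C)C)c1cc2OC(c3ccccc3)(c3ccccc3)Oc2c(c1)Oc1ccc(cc1)CCc1cccc(OCc2ccccc2)c1O/C(Cl)=C\Cl
F12 | step 14 | trimethylsilyl ether of 25 | C[Si](C)(C)OC1C=C(C1)C[C@H](O[Si](C)(C)C(C)(C)C)c1cc2OC(c3ccccc3)(c3ccccc3)Oc2c(c1)Oc1ccc(cc1)CCc1cccc(OCc2ccccc2)c1OC#C
F13 | step 20 | (S)-TBS ether of the target (three phenols free) | c1cc2cc(c1)C[C@H](O[Si](C)(C)C(C)(C)C)c1cc(O)c(O)c(c1)Oc1ccc(cc1)CCc1cccc(O)c1O2
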